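**Plan**

Numbering: phthalide numbering, with primed atoms for the unit inside the bicyclo[2.2.2]octene (bridgeheads C4' and C7'; inter-unit bonds C6–C7' and C7–C4'). Ring A = C3a, C4, C5, C6, C7, C7a; ring B = C6, C7, C4', C5', C6', C7'. α is the face of ring B that carries H-6 and H-7, β the face that carries the ring A bonds.
Enabling feature: C1'–C7a'–C3a'–C3' is a 1,4-dicarbonyl chain, so C7a' and C3a' are both enolate carbons. They hang from C7' and C4', 1,4-cis on the α face of ring B, and joining them closes the third bridge of the bicyclo[2.2.2]octene anti to ring A.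
Retrosynthetic cuts: unprimed lactone at O2–C1 and C1–C7a (CO) and at C3–C3a (pentanoyl); primed lactone at O2'–C1' and C3'–C8' (butyl); C7a'=C3a' back to C7a'–C3a', which is cut next (two enolates); then C4'–C3a' (Michael), C7'–C7a' (alkylation), and C6–C7' together with C7–C4' (Diels–Alder).
Forward order of rings: ring A is bought as 2-cyclohexen-1-one, ring B is fused to it by cycloaddition, and the two acetic arms are attached. The oxidative coupling then closes the bicyclo[2.2.2]octene, and the primed and finally the unprimed butylidene lactone are closed.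
Stereochemistry: C6 and C7 come from a catalytic enantioselective Diels–Alder reaction (cis fusion from suprafacial addition). C7' and C4' are set by substrate control, each arm entering α, trans to its ring A neighbour. C6' is set by hydride attack on the ketone face turned away from ring A, and both Z alkenes by allylic-strain (thermodynamic) control.

Key step: step 8

Assumption: the (S)-configured oxazaborolidinium catalyst is taken to direct the diene to the Si face of C3 of 2-cyclohexen-1-one; if the sense is the opposite, the equally available (R)-catalyst is used and nothing else changes.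

**Route**

Step 1
Reactants: 1 methyl vinyl ketone
Product: 2 2-(triisopropylsilyloxy)buta-1,3-diene
Conditions: TIPSOTf (1.05 equiv), Et3N (1.5 equiv), Et2O, 0 °C → rt
Reagents that add atoms: triisopropylsilyl triflate, CC(C)[Si](C(C)C)(C(C)C)OS(=O)(=O)C(F)(F)F
Why: O-Silylation of the methyl ketone enol (soft enolisation with a silyl triflate and an amine) gives the cross-conjugated 2-silyloxydiene, and TIPS is chosen because this enol ether has to survive the strong acid catalyst of step 2.

Step 2
Reactants: 3 2-cyclohexen-1-one; 2 2-(triisopropylsilyloxy)buta-1,3-diene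
Product: 4 (4aR,8aS)-6-(triisopropylsilyloxy)-3,4,4a,5,8,8a-hexahydronaphthalen-1(2H)-one (cis-fused adduct: C7a ketone, C5'=C6' TIPS enol ether)
Conditions: (S)-3,3-diphenyl-1-(2-methylphenyl)tetrahydro-1H,3H-pyrrolo[1,2-c][1,3,2]oxazaborole (20 mol%), (CF3SO2)2NH (18 mol%), CH2Cl2, −20 → 4 °C
Reagents that add atoms: none
Why: Enantioselective Diels–Alder reaction catalysed by a cationic (N-protonated) oxazaborolidine: boron binds the enone oxygen, lowers the LUMO of this otherwise sluggish dienophile and shields one face, the 2-silyloxy group steers the nucleophilic diene terminus to the β-carbon C6 ("para" adduct, oxygen at C6'), suprafacial addition makes the ring fusion cis, and the face choice of the catalyst sets C6 and C7 in the absolute sense.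

Step 3
Reactants: 4 cis-fused adduct
Product: 5 C7a ethylene ketal of 4
Conditions: (Me3SiOCH2)2 (1.5 equiv), Me3SiOTf (5 mol%), CH2Cl2, −78 → −40 °C; pyridine quench
Reagents that add atoms: 1,2-bis(trimethylsilyloxy)ethane, C[Si](C)(C)OCCO[Si](C)(C)C
Why: Noyori ketalisation (aprotic, low temperature) masks the only ketone without passing through its enol, so the epimerisable cis fusion at C7 is kept, and the hindered TIPS enol ether is too poor a nucleophile to be drawn into an aldol-type reaction with the transient oxocarbenium ion.

Step 4
Reactants: 5 ketal TIPS enol ether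
Product: 6 cis-fused enone ketal (C6' ketone, C4'=C5' alkene, C7a dioxolane)
Conditions: Pd(OAc)2 (10 mol%), O2 (1 atm), DMSO, 45 °C
Reagents that add atoms: none
Why: Saegusa–Ito oxidation: divalent palladium replaces silicon regiospecifically to give the C5' palladium enolate, β-hydride loss can only involve C4', and oxygen returns zerovalent palladium to the divalent state, so the C4'=C5' enone forms with its carbonyl at C6' and no stereocentre is touched.

Step 5
Reactants: 6 enone ketal; 7 tert-butyl bromoacetate
Product: 9 enone ketal bearing an α-CH2CO2t-Bu arm at C7' (trans to the C6–C5 bond), via lithium dienolate 8 (not isolated)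
Conditions: LDA (1.1 equiv), THF, −78 °C; 7 (1.3 equiv), DMPU, −78 → −40 °C
Reagents that add atoms: tert-butyl bromoacetate 7, CC(C)(C)OC(=O)CBr
Why: Kinetic α'-deprotonation of the enone with LDA gives the cross-conjugated dienolate 8 rather than the extended one (H-7 stays), and SN2 alkylation takes place on the convex α face because the β face always carries a pseudoaxial ring A bond, which sets C7' with the arm trans to C6–C5.

Step 6
Reactants: 9 C7'-alkylated enone; 10 1-(tert-butyldimethylsilyloxy)-1-methoxyethene
Product: 11 C5'=C6' TBS enol ether with α-CH2CO2t-Bu at C7' and α-CH2CO2Me at C4' (arms 1,4-cis)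
Conditions: 10 (1.5 equiv), LiClO4 (10 mol%), MeCN, rt → 40 °C
Reagents that add atoms: 1-(tert-butyldimethylsilyloxy)-1-methoxyethene 10, C=C(OC)O[Si](C)(C)C(C)(C)C
Why: Mukaiyama–Michael addition with silyl transfer: in the half-chair with C7–C7a pseudoaxial and the C7' arm equatorial, axial attack at C4' comes from the α face, trans to the dioxolane-bearing substituent on C7 (the usual trans result for 4-substituted cyclohexenones), which sets C4' 1,4-cis to the C7' arm, while the TBS group ends on the C6' oxygen, so this carbonyl is masked as the C5'=C6' enol ether at no extra cost and C7' can no longer epimerise.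

Step 7
Reactants: 11 diester enol ether
Product: 12 key-step precursor: as 11, with the C4' arm now CH2C(O)N(OMe)Me
Conditions: MeNH(OMe)·HCl (1.6 equiv), i-PrMgCl (3.2 equiv), THF, −20 → 0 °C
Reagents that add atoms: N,O-dimethylhydroxylamine hydrochloride, CNOC.Cl
Why: Aminolysis by the magnesium amide (Weinreb amide synthesis) takes the unhindered methyl ester and leaves the tert-butyl ester, the enol ether and the ketal alone, so the two arms become chemically distinct: future C1' is an ester, future C3' an amide that can later stop a Grignard reagent at the ketone.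

Step 8
Reactants: 12 key-step precursor
Product: 14 bridged ester amide (new C7a'–C3a' bridge anti to ring A; epimers at C7a' and C3a'), via dilithium bis-enolate 13 (not isolated)
Conditions: LDA (2.3 equiv), THF (0.01 M), −78 °C; Fe(acac)3 (2.2 equiv) in THF, −78 °C → rt
Reagents that add atoms: none
Why: LDA removes the only acidic hydrogens (one α-CH2 in each arm, since C7a is a ketal and C6' an enol ether), and Fe(acac)3, a one-electron oxidant of trivalent iron, turns one lithium enolate into an α-carbonyl radical that is captured by the carbon of the neighbouring enolate, a second one-electron oxidation of the resulting radical anion completing the C7a'–C3a' bond. The closest known reaction type is the intramolecular oxidative heterocoupling of an ester enolate with an amide enolate by salts of trivalent iron or divalent copper, which has closed bicyclo[2.2.2]diazaoctanes and other bridged rings, together with the oxidative cyclisation of diester bis-enolates to cyclohexane-1,2-dicarboxylates. The one new ring (C7', C7a', C3a', C4', C5', C6') closes in a 6-exo-trig mode from a boat form of ring B in which both α arms are pseudoaxial. That boat is cheaper here than in a saturated bis-ketal, because C5' and C6' are trigonal and A(1,2) strain with the OTBS group already pushes the C7' arm pseudoaxial, and as both arms lie on the α face the bridge can only form anti to ring A. C7a' and C3a' arise without control (the trans ester/amide pair should dominate, since the cis pair is eclipsed on the rigid bridge), which is harmless because step 9 makes both carbons trigonal. The step needs ring closure to beat dimerisation and needs union of the two unlike arms: high dilution and the 1,4-cis placement of the arms secure this, and the unlike carbonyl groups keep C1' and C3' distinguishable afterwards.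

Step 9
Reactants: 14 bridged ester amide
Product: 18 bicyclo[2.2.2]octadiene with the C7a'=C3a' alkene (CO2t-Bu on C7a'; C(O)N(OMe)Me on C3a') beside the C5'=C6' TBS enol ether, via lithium ester enolate 15 (not isolated), via phenylselenide 16 (not isolated), via selenoxide 17 (not isolated)
Conditions: LDA (1.2 equiv), THF, −78 °C; PhSeBr (1.2 equiv), −78 °C; crude selenide: mCPBA (1.0 equiv), CH2Cl2, −78 °C; i-Pr2NH (3 equiv), −78 °C → rt
Reagents that add atoms: none
Why: α-Selenenylation of the ester enolate followed by selenoxide syn elimination: selenium enters opposite to the neighbouring amide group and hence eclipsed with H-3a', the only other β-hydrogen sits on the bridgehead C7' and cannot be lost (Bredt's rule), so all epimers of 14 converge on the C7a'=C3a' alkene, while oxidation at selenium at −78 °C is far faster than epoxidation of the enol ether and the amine intercepts PhSeOH before it can add to that enol ether.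

Step 10
Reactants: 18 bicyclo[2.2.2]octadiene
Product: 19 C6' ketone (bicyclo[2.2.2]oct-2-en-5-one core; ester, amide and ketal unchanged)
Conditions: TBAF (1.1 equiv), AcOH (1.2 equiv), THF, 0 °C
Reagents that add atoms: none
Why: Fluoride cleaves the O–Si bond of the enol ether and acetic acid protonates C5' (silyl enol ether cleavage), while ketal, tert-butyl ester and Weinreb amide are untouched and the alkene cannot move into conjugation because both neighbouring carbons are bridgeheads.

Step 11
Reactants: 19 C6' ketone
Product: 20 (6'R)-alcohol, with OH pointing toward ring A and anti to the C7a'=C3a' bridge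
Conditions: NaBH4 (1.0 equiv), MeOH, −20 °C
Reagents that add atoms: none
Why: Borohydride reduction under steric approach control: the face of the C6' carbonyl that looks toward the C6–C7 bridge is blocked by C5H2 of ring A, which lies 1,3-syn to an incoming nucleophile, so hydride arrives from the side of the C7a'=C3a' bridge and the hydroxyl group is pushed toward ring A (6'R), while ester, amide and the tetrasubstituted alkene are inert to NaBH4.

Step 12
Reactants: 20 alcohol; 21 n-butylmagnesium chloride
Product: 22 keto ester (C3a'–C(O)Bu, C7a'–CO2t-Bu, free 6'-OH, C7a ketal)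
Conditions: 21 (3 equiv), THF, −40 → 0 °C; aq NH4Cl
Reagents that add atoms: n-butylmagnesium chloride 21, CCCC[Mg]Cl
Why: Weinreb ketone synthesis: after the first equivalent has deprotonated the hydroxyl group, the Grignard reagent adds to the N-methoxy-N-methylamide, magnesium chelation stops the addition at the ketone level, and the tert-butyl ester and the fully substituted, bridgehead-flanked alkene are too hindered to compete.

Step 13
Reactants: 22 keto ester
Product: 24 primed (Z)-butylidene lactone with free 6'-OH and free C7a ketone, via hydroxybutenolide 23 (not isolated)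
Conditions: CF3CO2H/CH2Cl2/H2O (10:10:1), 0 °C → rt; then evaporation from toluene
Reagents that add atoms: water, O
Why: All acid-labile groups fall in one operation: E1 acidolysis of the tert-butyl ester, ring–chain tautomerism of the γ-keto acid to hydroxybutenolide 23, acid-catalysed dehydration to the more stable Z-butylidene lactone (propyl on the side of O2', away from H-4'), driven to completion by azeotropic removal of water, and hydrolysis of the dioxolane, after which C7 cannot epimerise because a trans fusion of ring A to the bicyclo[2.2.2]octene would be highly strained.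

Step 14
Reactants: 24 hydroxy ketone
Product: 25 6'-O-triethylsilyl ether of 24
Conditions: Et3SiOTf (1.2 equiv), 2,6-lutidine (2 equiv), CH2Cl2, −78 °C
Reagents that add atoms: triethylsilyl triflate, CC[Si](CC)(CC)OS(=O)(=O)C(F)(F)F
Why: Silylation with a silyl triflate and a hindered pyridine base reaches even this crowded secondary alcohol at −78 °C, where the ketone is not enolised, and shields the hydroxyl group from the acyl chloride and the triflic anhydride of the next two steps.

Step 15
Reactants: 25 silyl ether ketone; 26 pentanoyl chloride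
Product: 27 C3a-pentanoyl derivative of 25 (β-diketone, drawn as the C7a enol)
Conditions: MgBr2·OEt2 (2.5 equiv), i-Pr2NEt (3 equiv), 26 (1.3 equiv), CH2Cl2, rt
Reagents that add atoms: pentanoyl chloride 26, CCCCC(=O)Cl
Why: Soft-enolisation Claisen-type C-acylation: MgBr2 and the amine enolise only the ketone, toward the CH2 group C3a rather than the tertiary and shielded C7, the chelated magnesium β-diketonate is the thermodynamic sink, and strong base, which would attack or deprotonate the butylidene lactone, is avoided.

Step 16
Reactants: 27 β-diketone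
Product: 28 C7a enol triflate (C7a=C3a alkene inside ring A, pentanoyl group on C3a)
Conditions: Tf2O (1.1 equiv), i-Pr2NEt (1.5 equiv), CH2Cl2, −78 °C
Reagents that add atoms: triflic anhydride, O=S(=O)(OS(=O)(=O)C(F)(F)F)C(F)(F)F
Why: O-Sulfonylation of the β-diketone enolate goes to the ring oxygen because this places the tetrasubstituted alkene inside the six-membered ring in conjugation with the acyl group, whereas the exocyclic alternative would suffer A(1,3) strain between its butyl or triflate group and C4H2.

Step 17
Reactants: 28 enol triflate; 29 carbon monoxide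
Product: 30 6'-O-triethylsilyl ether of the target
Conditions: Pd(PPh3)4 (10 mol%), CO (1 atm), Et3N (2 equiv), MeCN, 60 °C
Reagents that add atoms: carbon monoxide 29, [C-]#[O+]
Why: Palladium-catalysed carbonylative lactonisation: zerovalent palladium inserts into the C7a–OTf bond, CO insertion gives the acylpalladium species, and the enol oxygen of the neighbouring pentanoyl group captures it in a 5-exo closure (the reaction type known for β-halo enones and o-halophenyl ketones), the Z alkene resulting because the enol with its propyl group turned away from C4H2 is the one free of A(1,3) strain.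

Step 18
Reactants: 30 silyl ether
Product: 31 target CNP0289078.2, (3Z,3'Z,6S,7R,4'R,6'R,7'S)
Conditions: HF·pyridine, THF, 0 °C
Reagents that add atoms: none
Why: Fluoride-induced cleavage of the triethylsilyl ether under mildly acidic conditions leaves untouched both enol lactones, which would not survive a basic deprotection.

**Compound list**

1 | methyl vinyl ketone | CC(=O)C=C | starting material
2 | 2-(triisopropylsilyloxy)buta-1,3-diene | C=CC(=C)O[Si](C(C)C)(C(C)C)C(C)C | intermediate
3 | 2-cyclohexen-1-one | O=C1C=CCCC1 | starting material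
4 | (4aR,8aS)-6-(triisopropylsilyloxy)-3,4,4a,5,8,8a-hexahydronaphthalen-1(2H)-one | O=C1CCC[C@@H]2CC(O[Si](C(C)C)(C(C)C)C(C)C)=CC[C@H]12 | intermediate
5 | C7a ethylene ketal of 4 | O1CCOC12CCC[C@@H]3CC(O[Si](C(C)C)(C(C)C)C(C)C)=CC[C@H]23 | intermediate
6 | cis-fused enone ketal | O1CCOC12CCC[C@@H]3CC(=O)C=C[C@H]23 | intermediate
7 | tert-butyl bromoacetate | CC(C)(C)OC(=O)CBr | starting material
8 | lithium cross-conjugated dienolate of 6 | O1CCOC12CCC[C@@H]3C=C([O-])C=C[C@H]23.[Li+] | intermediate
9 | enone ketal with α-CH2CO2t-Bu at C7' | O1CCOC12CCC[C@@H]3[C@@H](CC(=O)OC(C)(C)C)C(=O)C=C[C@H]23 | intermediate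
10 | 1-(tert-butyldimethylsilyloxy)-1-methoxyethene | C=C(OC)O[Si](C)(C)C(C)(C)C | starting material
11 | diester TBS enol ether (arms at C7' and C4' both α) | O1CCOC12CCC[C@@H]3[C@@H](CC(=O)OC(C)(C)C)C(O[Si](C)(C)C(C)(C)C)=C[C@@H](CC(=O)OC)[C@H]23 | intermediate
12 | key-step precursor (tert-butyl ester arm at C7', Weinreb amide arm at C4') | O1CCOC12CCC[C@@H]3[C@@H](CC(=O)OC(C)(C)C)C(O[Si](C)(C)C(C)(C)C)=C[C@@H](CC(=O)N(C)OC)[C@H]23 | intermediate
13 | dilithium bis-enolate of 12 | O1CCOC12CCC[C@@H]3[C@@H](C=C([O-])OC(C)(C)C)C(O[Si](C)(C)C(C)(C)C)=C[C@@H](C=C([O-])N(C)OC)[C@H]23.[Li+].[Li+] | intermediate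
14 | key-step product, bridged ester amide (epimers at C7a' and C3a') | O1CCOC12CCC[C@@H]3[C@H]4C(C(=O)OC(C)(C)C)C(C(=O)N(C)OC)[C@H](C=C4O[Si](C)(C)C(C)(C)C)[C@H]23 | intermediate
15 | lithium ester enolate of 14 | O1CCOC12CCC[C@@H]3[C@H]4C(=C([O-])OC(C)(C)C)C(C(=O)N(C)OC)[C@H](C=C4O[Si](C)(C)C(C)(C)C)[C@H]23.[Li+] | intermediate
16 | C7a' phenylselenide | O1CCOC12CCC[C@@H]3[C@H]4C([Se]c5ccccc5)(C(=O)OC(C)(C)C)C(C(=O)N(C)OC)[C@H](C=C4O[Si](C)(C)C(C)(C)C)[C@H]23 | intermediate
17 | C7a' selenoxide | O1CCOC12CCC[C@@H]3[C@H]4C([Se](=O)c5ccccc5)(C(=O)OC(C)(C)C)C(C(=O)N(C)OC)[C@H](C=C4O[Si](C)(C)C(C)(C)C)[C@H]23 | intermediate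
18 | bicyclo[2.2.2]octadiene ester amide | O1CCOC12CCC[C@@H]3[C@H]4C(C(=O)OC(C)(C)C)=C(C(=O)N(C)OC)[C@H](C=C4O[Si](C)(C)C(C)(C)C)[C@H]23 | intermediate
19 | C6' ketone | O1CCOC12CCC[C@@H]3[C@H]4C(C(=O)OC(C)(C)C)=C(C(=O)N(C)OC)[C@H](CC4=O)[C@H]23 | intermediate
20 | (6'R)-alcohol | O1CCOC12CCC[C@@H]3[C@H]4C(C(=O)OC(C)(C)C)=C(C(=O)N(C)OC)[C@H](C[C@H]4O)[C@H]23 | intermediate
21 | n-butylmagnesium chloride | CCCC[Mg]Cl | starting material
22 | keto ester | O1CCOC12CCC[C@@H]3[C@H]4C(C(=O)OC(C)(C)C)=C(C(=O)CCCC)[C@H](C[C@H]4O)[C@H]23 | intermediate
23 | hydroxybutenolide (C3' epimers) | O=C1CCC[C@@H]2[C@H]3C4=C(C(O)(CCCC)OC4=O)[C@H](C[C@H]3O)[C@H]12 | intermediate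
24 | primed (Z)-butylidene lactone, 6'-OH, C7a ketone | O=C1CCC[C@@H]2[C@H]3C4=C(/C(=C/CCC)OC4=O)[C@H](C[C@H]3O)[C@H]12 | intermediate
25 | 6'-O-TES ether of 24 | O=C1CCC[C@@H]2[C@H]3C4=C(/C(=C/CCC)OC4=O)[C@H](C[C@H]3O[Si](CC)(CC)CC)[C@H]12 | intermediate
26 | pentanoyl chloride | CCCCC(=O)Cl | starting material
27 | C3a-pentanoyl β-diketone (enol form) | OC1=C(C(=O)CCCC)CC[C@@H]2[C@H]3C4=C(/C(=C/CCC)OC4=O)[C@H](C[C@H]3O[Si](CC)(CC)CC)[C@H]12 | intermediate
28 | C7a enol triflate | O=S(=O)(OC1=C(C(=O)CCCC)CC[C@@H]2[C@H]3C4=C(/C(=C/CCC)OC4=O)[C@H](C[C@H]3O[Si](CC)(CC)CC)[C@H]12)C(F)(F)F | intermediate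
29 | carbon monoxide | [C-]#[O+] | starting material
30 | 6'-O-TES ether of the target | CCC/C=C1\OC(=O)C2=C1CC[C@@H]1[C@H]3C4=C(/C(=C/CCC)OC4=O)[C@H](C[C@H]3O[Si](CC)(CC)CC)[C@H]21 | intermediate
31 | CNP0289078.2 | CCC/C=C1\OC(=O)C2=C1CC[C@@H]1[C@H]3C4=C(/C(=C/CCC)OC4=O)[C@H](C[C@H]3O)[C@H]21 | target

**Step count**

Total steps: 18. Longest linear sequence: 18 (1 → 31), or 17 counted from 2-cyclohexen-1-one 3.

**Steps most likely to fail**

Step 8 (oxidative closure).
- What may go wrong: the boat-like conformer may be populated too little, so that intermolecular dimerisation, simple reprotonation after electron transfer, or base-induced loss of the N-methoxy group outruns the ring closure.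
- Fallback: from 6, back at 22. The bicyclic core is assembled by cycloaddition instead.
- Dienolate 8, made from 6 as in step 5, is trapped with TBSCl to give the 2-silyloxy-1,3-cyclohexadiene F1.
- tert-Butyl propiolate is lithiated (LDA, −78 °C) and added to pentanal to give the propargylic alcohol F2, which Dess–Martin periodinane oxidises to the ynone ester F3.
- F1 and F3 combine in toluene at 60 °C in a Diels–Alder reaction on the α face. The nucleophilic diene terminus C7' bonds to the alkyne carbon β to the ketone, giving the bicyclooctadiene keto ester F4.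
- Buffered TBAF frees the C6' carbonyl (diketone F5). NaBH4 in MeOH/CH2Cl2 at −78 °C, which takes an isolated ketone before a conjugated one, reduces C6' from the alkene side and delivers 22.

Step 2 (enantioselective cycloaddition).
- What may go wrong: 2-cyclohexen-1-one is a weak dienophile, so slow turnover, protodesilylation of the diene by the acid catalyst, or insufficient facial selectivity may result.
- Fallback: from 2 and 3, back at 4. Absolute control is moved from catalysis to resolution.
- EtAlCl2 in toluene promotes the racemic cycloaddition to the racemic adduct F6.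
- NaBH4 attacks the convex face to give the racemic alcohol F7.
- Esterification with (S)-2-methoxy-2-phenylacetic acid (N,N'-dicyclohexylcarbodiimide, 4-(dimethylamino)pyridine) gives the diastereomeric ester F8 and its diastereomer F9, which are separated by chromatography.
- K2CO3 in MeOH releases the resolved alcohol F10 from F8, and Dess–Martin periodinane (NaHCO3 buffer) oxidises it to 4.

Step 17 (carbonylative lactonisation).
- What may go wrong: oxidative addition at the crowded C7a may be slow, the triflate may be hydrolysed or reduced, or the acylpalladium species may be captured other than by the enol oxygen.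
- Fallback: from 28, back at 31. Carbonylation and ring closure are separated.
- Hydroxycarbonylation of 28 (Pd(OAc)2, 1,1'-bis(diphenylphosphino)ferrocene, KOAc, CO 1 atm, DMSO, 60 °C, aqueous work-up) gives the acid, which closes onto the C3 ketone as the hydroxybutenolide F11.
- CF3CO2H in CH2Cl2 then dehydrates F11 to the Z-butylidene lactone and removes the silyl group in the same operation, giving 31 directly.

Further compounds
F1 | step 8 | 2-(tert-butyldimethylsilyloxy)-1,3-cyclohexadiene ketal derived from 6 | O1CCOC12CCC[C@@H]3C=C(O[Si](C)(C)C(C)(C)C)C=C[C@H]23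
F2 | step 8 | tert-butyl 4-hydroxyoct-2-ynoate (racemic) | CCCCC(O)C#CC(=O)OC(C)(C)C
F3 | step 8 | tert-butyl 4-oxooct-2-ynoate | CCCCC(=O)C#CC(=O)OC(C)(C)C
F4 | step 8 | bicyclooctadiene keto ester with C5'=C6' TBS enol ether | O1CCOC12CCC[C@@H]3[C@H]4C(C(=O)OC(C)(C)C)=C(C(=O)CCCC)[C@H](C=C4O[Si](C)(C)C(C)(C)C)[C@H]23
F5 | step 8 | diketone (C6' and C3' ketones) | O1CCOC12CCC[C@@H]3[C@H]4C(C(=O)OC(C)(C)C)=C(C(=O)CCCC)[C@H](CC4=O)[C@H]23
F6 | step 2 | racemic cis-fused adduct | O=C1CCC[C@@H]2CC(O[Si](C(C)C)(C(C)C)C(C)C)=CC[C@H]12.O=C1CCC[C@H]2CC(O[Si](C(C)C)(C(C)C)C(C)C)=CC[C@@H]12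
F7 | step 2 | racemic C7a alcohol (OH cis to the ring B bonds) | O[C@@H]1CCC[C@@H]2CC(O[Si](C(C)C)(C(C)C)C(C)C)=CC[C@H]12.O[C@H]1CCC[C@H]2CC(O[Si](C(C)C)(C(C)C)C(C)C)=CC[C@@H]12
F8 | step 2 | (S)-2-methoxy-2-phenylacetate of the (1R,4aR,8aS)-alcohol | CO[C@H](C(=O)O[C@@H]1CCC[C@@H]2CC(O[Si](C(C)C)(C(C)C)C(C)C)=CC[C@H]12)c1ccccc1
F9 | step 2 | (S)-2-methoxy-2-phenylacetate of the (1S,4aS,8aR)-alcohol | CO[C@H](C(=O)O[C@H]1CCC[C@H]2CC(O[Si](C(C)C)(C(C)C)C(C)C)=CC[C@@H]12)c1ccccc1
F10 | step 2 | resolved (1R,4aR,8aS)-alcohol | O[C@@H]1CCC[C@@H]2CC(O[Si](C(C)C)(C(C)C)C(C)C)=CC[C@H]12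
F11 | step 17 | unprimed hydroxybutenolide, 6'-O-TES (C3 epimers) | CCCCC1(O)OC(=O)C2=C1CC[C@@H]1[C@H]3C4=C(/C(=C/CCC)OC4=O)[C@H](C[C@H]3O[Si](CC)(CC)CC)[C@H]21
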